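**Plan**

1. The target is an ent-labdane diterpenol (3R,5S,9R,10S; labdane numbering C1–C20 is used for positions throughout) esterified at O15 with 30-hydroxytriacontanoic acid.
2. Retrosynthetic cuts, in order: the O15–acyl bond; C8–C17 (methyl onto a C7 enol triflate); C8–C9 of ring B (acyl radical closure); C9=C11 (Wittig); then C1–C10 and C4–C5 of ring A together ([4+2]).
3. Enabling feature: ring A has its oxygen at C3, next to the gem-dimethyl carbon C4 and 1,4 to the quaternary C10, whose substituent C9 can be a formyl group. That is the retron of a 2-siloxydiene (C1=C2–C3(OSi)=C4Me2) adding across an (E)-2-methylenal (C5=C10–C9HO).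
4. Forward order: ring A (Diels–Alder), C11–C15 chain on C9 (Wittig), ring B (6-exo acyl radical cyclisation giving the C8 ketone), C17 (Fe-catalysed methylation of the enol triflate), C3 unmasked and reduced, then esterification with a C30 acid built from two C15 units.
5. Stereochemistry: C5/C10 relative from the E-enal (suprafacial addition), absolute from a chiral oxazaborolidine catalyst; C9 by equilibration α to the C8 ketone; C3 by axial hydride delivery; 13E from E-selective SeO2 oxidation of a prenyl ether.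

Key step: step 3

Assumption: the sense of induction of the (S)-catalyst in step 3 is assigned from the formyl C–H···O binding model for α-substituted enals; if it proved opposite, the mirror-image catalyst would be used and nothing else would change.

**Route**

Step 1
Reactants: 1 4-methylpent-1-en-3-one
Product: 2 triisopropyl[(4-methylpenta-1,3-dien-3-yl)oxy]silane
Conditions: TIPSOTf, Et3N, CH2Cl2, 0 °C
Reagents that add atoms: triisopropylsilyl trifluoromethanesulfonate, CC(C)[Si](C(C)C)(C(C)C)OS(=O)(=O)C(F)(F)F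
Why: Soft enolisation (silyl enol ether formation) of a ketone whose only enolisable hydrogen is the isopropyl methine should give the fully substituted siloxydiene regiospecifically, with no stereocentre formed.

Step 2
Reactants: 3 methyl 4-oxobutanoate; 4 2-(triphenyl-λ5-phosphanylidene)propanal
Product: 5 methyl (4E)-5-methyl-6-oxohex-4-enoate
Conditions: toluene, 80 °C
Reagents that add atoms: none
Why: Wittig olefination with a formyl-stabilised ylide is E-selective, so the chain and the formyl group should end up trans on the new trisubstituted alkene, which later encodes the trans ring fusion.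

Step 3
Reactants: 2 triisopropyl[(4-methylpenta-1,3-dien-3-yl)oxy]silane; 5 methyl (4E)-5-methyl-6-oxohex-4-enoate
Product: 6 methyl 3-[(1R,6R)-6-formyl-2,2,6-trimethyl-3-(triisopropylsilyloxy)cyclohex-3-en-1-yl]propanoate
Conditions: B-(o-tolyl)oxazaborolidine from (S)-α,α-diphenylprolinol, activated with AlBr3 (10 mol%), CH2Cl2, −78 °C to −40 °C
Reagents that add atoms: none
Why: The AlBr3-activated oxazaborolidine binds the formyl group of 5 and lowers its LUMO, so that diene 2 should add in a highly asynchronous [4+2] cycloaddition in which the nucleophilic enol-ether terminus (C4, CMe2) bonds first to the enal β-carbon (C5) and C1 then closes onto the α-carbon (C10); the closest known reaction type is the enantioselective Lewis-acid-catalysed Diels–Alder reaction of 2-siloxydienes with α-substituted enals. Ring A is the only ring formed and closes in the [4πs+2πs] mode (in the stepwise limit a Mukaiyama–Michael addition followed by 6-endo-trig collapse of the enolate onto the siloxyallyl cation). The regiochemistry (siloxy carbon 1,4 to the formyl-bearing carbon) follows from the matched polarisation of both partners and is reinforced sterically because the CMe2 terminus avoids the fully substituted C10. The C5/C10 relationship is fixed by suprafacial addition to the E-alkene: the formyl group and the C6 chain stay trans, so C5–H and C10–CH3 end up anti as the trans ring fusion requires, and no endo/exo issue arises because C3 is sp2. The absolute configuration comes from the catalyst, whose phenyl group shields the C10-Si/C5-Re face of the s-trans enal so that the diene enters on the C10-Re/C5-Si face to give (1R,6R)-6. The step needs conjugate rather than 1,2-attack at the formyl group, which the bulk of the tetrasubstituted enol-ether terminus and the low temperature should secure, and tolerance of the ester, which binds the catalyst far less strongly than the aldehyde.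

Step 4
Reactants: 7 3-methylbut-2-en-1-ol
Product: 8 tert-butyldimethyl[(3-methylbut-2-en-1-yl)oxy]silane
Conditions: TBSCl, imidazole, CH2Cl2, rt
Reagents that add atoms: tert-butyldimethylsilyl chloride, CC(C)(C)[Si](C)(C)Cl
Why: Standard silyl ether protection of a primary alcohol, with no stereocentre involved.

Step 5
Reactants: 8 tert-butyldimethyl[(3-methylbut-2-en-1-yl)oxy]silane
Product: 9 (2E)-4-(tert-butyldimethylsilyloxy)-2-methylbut-2-en-1-ol
Conditions: SeO2 (cat.), t-BuOOH, CH2Cl2, 0 °C to rt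
Reagents that add atoms: tert-butyl hydroperoxide, CC(C)(C)OO (oxygen donor, relayed by selenium dioxide, O=[Se]=O)
Why: Riley allylic oxidation (ene reaction then [2,3]-shift) attacks the methyl group trans to the chain of a trisubstituted alkene, which should set the E geometry of the future C13=C14 bond.

Step 6
Reactants: 9 (2E)-4-(tert-butyldimethylsilyloxy)-2-methylbut-2-en-1-ol
Product: 10 [(2E)-4-bromo-3-methylbut-2-en-1-yl]oxy(tert-butyl)dimethylsilane
Conditions: CBr4, PPh3, CH2Cl2, 0 °C
Reagents that add atoms: tetrabromomethane, BrC(Br)(Br)Br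
Why: The Appel reaction converts the primary allylic alcohol into the bromide under neutral conditions, without allylic transposition or loss of the silyl ether.

Step 7
Reactants: 11 methyltriphenylphosphonium bromide; 10 [(2E)-4-bromo-3-methylbut-2-en-1-yl]oxy(tert-butyl)dimethylsilane
Product: 13 [(3E)-5-(tert-butyldimethylsilyloxy)-3-methylpent-3-en-1-yl]triphenylphosphonium bromide, via methylenetriphenylphosphorane 12 (not isolated)
Conditions: n-BuLi, THF, 0 °C; then 10, −78 °C to rt; salt precipitated with Et2O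
Reagents that add atoms: none
Why: SN2 alkylation of the methylide by the primary allylic bromide should give the one-carbon-extended phosphonium salt, which precipitates and so escapes a second alkylation, leaving the alkene geometry untouched.

Step 8
Reactants: 13 [(3E)-5-(tert-butyldimethylsilyloxy)-3-methylpent-3-en-1-yl]triphenylphosphonium bromide; 6 methyl 3-[(1R,6R)-6-formyl-2,2,6-trimethyl-3-(triisopropylsilyloxy)cyclohex-3-en-1-yl]propanoate
Product: 15 methyl 3-[(1S,6S)-6-[(1Z,4E)-6-(tert-butyldimethylsilyloxy)-4-methylhexa-1,4-dien-1-yl]-2,2,6-trimethyl-3-(triisopropylsilyloxy)cyclohex-3-en-1-yl]propanoate, via phosphorus ylide 14 (not isolated)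
Conditions: KN(SiMe3)2, THF, −78 °C to 0 °C; then 6, −78 °C to rt
Reagents that add atoms: none
Why: Wittig olefination of the hindered but non-enolisable aldehyde with a salt-free unstabilised ylide should give the Z-alkene and spare the methyl ester at low temperature; the C9=C11 geometry is erased in step 10 and is of no consequence.

Step 9
Reactants: 15 methyl 3-[(1S,6S)-6-[(1Z,4E)-6-(tert-butyldimethylsilyloxy)-4-methylhexa-1,4-dien-1-yl]-2,2,6-trimethyl-3-(triisopropylsilyloxy)cyclohex-3-en-1-yl]propanoate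
Product: 16 Se-phenyl 3-[(1S,6S)-6-[(1Z,4E)-6-(tert-butyldimethylsilyloxy)-4-methylhexa-1,4-dien-1-yl]-2,2,6-trimethyl-3-(triisopropylsilyloxy)cyclohex-3-en-1-yl]propaneselenoate
Conditions: Me2AlSePh (from AlMe3 and PhSeH, toluene, 0 °C), CH2Cl2, 0 °C to rt
Reagents that add atoms: dimethylaluminium benzeneselenolate, C[Al](C)[Se]c1ccccc1 (made in the flask from trimethylaluminium, C[Al](C)C, and benzeneselenol, [SeH]c1ccccc1)
Why: Acyl transfer from the aluminium selenolate turns a methyl ester directly into the Se-phenyl selenoester (the acyl radical precursor) without base, so C5 and C10 are not disturbed.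

Step 10
Reactants: 16 Se-phenyl 3-[(1S,6S)-6-[(1Z,4E)-6-(tert-butyldimethylsilyloxy)-4-methylhexa-1,4-dien-1-yl]-2,2,6-trimethyl-3-(triisopropylsilyloxy)cyclohex-3-en-1-yl]propaneselenoate
Product: 17 (1S,4aS,8aR)-1-[(3E)-5-(tert-butyldimethylsilyloxy)-3-methylpent-3-en-1-yl]-5,5,8a-trimethyl-6-(triisopropylsilyloxy)-3,4,4a,5,8,8a-hexahydronaphthalen-2(1H)-one
Conditions: Bu3SnH (syringe pump), AIBN, benzene (0.005 M), 80 °C; then DBU, CH2Cl2, rt
Reagents that add atoms: none
Why: Stannyl radical abstraction of the phenylseleno group gives the acyl radical, which should close ring B by 6-exo-trig attack on C9 of the 1,2-disubstituted alkene (tin hydride acyl radical cyclisation) rather than on the electron-rich enol ether, and because C9 is α to the new C8 ketone the DBU treatment places the side chain equatorial.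

Step 11
Reactants: 17 (1S,4aS,8aR)-1-[(3E)-5-(tert-butyldimethylsilyloxy)-3-methylpent-3-en-1-yl]-5,5,8a-trimethyl-6-(triisopropylsilyloxy)-3,4,4a,5,8,8a-hexahydronaphthalen-2(1H)-one
Product: 19 (1S,4aS,8aR)-1-[(3E)-5-(tert-butyldimethylsilyloxy)-3-methylpent-3-en-1-yl]-5,5,8a-trimethyl-6-(triisopropylsilyloxy)-1,4,4a,5,8,8a-hexahydronaphthalen-2-yl trifluoromethanesulfonate, via potassium enolate 18 (not isolated)
Conditions: KN(SiMe3)2, THF, −78 °C; then PhNTf2, −78 °C to 0 °C
Reagents that add atoms: N-phenylbis(trifluoromethanesulfonimide), O=S(=O)(N(c1ccccc1)S(=O)(=O)C(F)(F)F)C(F)(F)F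
Why: Kinetic deprotonation with the bulky amide base should occur at the unhindered C7 methylene and not at the tertiary C9 next to quaternary C10, and O-triflation then fixes the C7=C8 enol triflate.

Step 12
Reactants: 19 (1S,4aS,8aR)-1-[(3E)-5-(tert-butyldimethylsilyloxy)-3-methylpent-3-en-1-yl]-5,5,8a-trimethyl-6-(triisopropylsilyloxy)-1,4,4a,5,8,8a-hexahydronaphthalen-2-yl trifluoromethanesulfonate
Product: 20 tert-butyldimethyl{[(2E)-3-methyl-5-[(1R,4aS,8aS)-2,5,5,8a-tetramethyl-6-(triisopropylsilyloxy)-1,4,4a,5,8,8a-hexahydronaphthalen-1-yl]pent-2-en-1-yl]oxy}silane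
Conditions: MeMgBr, Fe(acac)3 (5 mol%), THF/NMP, −30 °C to 0 °C
Reagents that add atoms: methylmagnesium bromide, C[Mg]Br
Why: Iron-catalysed cross-coupling of an alkenyl triflate with a methyl Grignard reagent should install C17 with the alkene held at C7=C8, fast enough at low temperature to spare both silyl groups.

Step 13
Reactants: 20 tert-butyldimethyl{[(2E)-3-methyl-5-[(1R,4aS,8aS)-2,5,5,8a-tetramethyl-6-(triisopropylsilyloxy)-1,4,4a,5,8,8a-hexahydronaphthalen-1-yl]pent-2-en-1-yl]oxy}silane
Product: 22 (2R,4aS,5R,8aS)-5-[(3E)-5-hydroxy-3-methylpent-3-en-1-yl]-1,1,4a,6-tetramethyl-1,2,3,4,4a,5,8,8a-octahydronaphthalen-2-ol, via keto alcohol 21 (not isolated)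
Conditions: Bu4NF, THF, 0 °C to rt; then MeOH, NaBH4, 0 °C
Reagents that add atoms: none
Why: Fluoride cleaves the allylic silyl ether and the silyl enol ether (the C3 ketone forms on protonation at C2), and NaBH4 should then deliver hydride axially to C3 on the face away from the axial methyl groups at C4 and C10, giving the equatorial (3R) alcohol.

Step 14
Reactants: 23 15-bromopentadecanoic acid
Product: 24 15-bromopentadecan-1-ol
Conditions: BH3·THF, THF, 0 °C to rt; MeOH quench
Reagents that add atoms: none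
Why: Borane reduces a carboxylic acid chemoselectively to the primary alcohol and leaves the primary alkyl bromide intact.

Step 15
Reactants: 24 15-bromopentadecan-1-ol
Product: 25 [(15-bromopentadecyl)oxy](tert-butyl)dimethylsilane
Conditions: TBSCl, imidazole, DMF/CH2Cl2, rt
Reagents that add atoms: tert-butyldimethylsilyl chloride, CC(C)(C)[Si](C)(C)Cl
Why: Silyl protection masks the hydroxyl group so that the bromide can be converted into a Grignard reagent.

Step 16
Reactants: 25 [(15-bromopentadecyl)oxy](tert-butyl)dimethylsilane; 23 15-bromopentadecanoic acid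
Product: 28 30-(tert-butyldimethylsilyloxy)triacontanoic acid, via Grignard reagent 26 (not isolated), via chloromagnesium carboxylate 27 (not isolated)
Conditions: 25: Mg, THF, 50 °C; 23: MeMgCl (1.0 equiv), THF, −20 °C; combined, Li2CuCl4 (3 mol%), −20 °C to rt; cold dilute HCl
Reagents that add atoms: none
Why: Copper-catalysed sp3–sp3 cross-coupling of an alkyl Grignard reagent with a primary alkyl bromide tolerates the preformed magnesium carboxylate and should join the two C15 halves into the C30 chain.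

Step 17
Reactants: 22 (2R,4aS,5R,8aS)-5-[(3E)-5-hydroxy-3-methylpent-3-en-1-yl]-1,1,4a,6-tetramethyl-1,2,3,4,4a,5,8,8a-octahydronaphthalen-2-ol; 28 30-(tert-butyldimethylsilyloxy)triacontanoic acid
Product: 29 (2E)-5-[(1R,4aS,6R,8aS)-6-hydroxy-2,5,5,8a-tetramethyl-1,4,4a,5,6,7,8,8a-octahydronaphthalen-1-yl]-3-methylpent-2-en-1-yl 30-(tert-butyldimethylsilyloxy)triacontanoate
Conditions: EDC·HCl, DMAP (cat.), CH2Cl2/THF, 0 °C to rt
Reagents that add atoms: none
Why: Steglich esterification should acylate the unhindered primary allylic C15 hydroxyl far faster than the secondary C3 hydroxyl flanked by quaternary C4, so C3 needs no protection.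

Step 18
Reactants: 29 (2E)-5-[(1R,4aS,6R,8aS)-6-hydroxy-2,5,5,8a-tetramethyl-1,4,4a,5,6,7,8,8a-octahydronaphthalen-1-yl]-3-methylpent-2-en-1-yl 30-(tert-butyldimethylsilyloxy)triacontanoate
Product: 30 (2E)-5-[(1R,4aS,6R,8aS)-6-hydroxy-2,5,5,8a-tetramethyl-1,4,4a,5,6,7,8,8a-octahydronaphthalen-1-yl]-3-methylpent-2-en-1-yl 30-hydroxytriacontanoate
Conditions: HF·pyridine, THF/pyridine, 0 °C to rt
Reagents that add atoms: none
Why: Buffered fluoride desilylation should remove the primary silyl ether without touching the allylic ester, the trisubstituted alkenes or the C3 alcohol.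

**Compound list**

1 | 4-methylpent-1-en-3-one | C=CC(=O)C(C)C | starting material
2 | triisopropyl[(4-methylpenta-1,3-dien-3-yl)oxy]silane | C=CC(O[Si](C(C)C)(C(C)C)C(C)C)=C(C)C | intermediate
3 | methyl 4-oxobutanoate | COC(=O)CCC=O | starting material
4 | 2-(triphenyl-λ5-phosphanylidene)propanal | CC(C=O)=P(c1ccccc1)(c1ccccc1)c1ccccc1 | starting material
5 | methyl (4E)-5-methyl-6-oxohex-4-enoate | COC(=O)CC/C=C(\C)C=O | intermediate
6 | methyl 3-[(1R,6R)-6-formyl-2,2,6-trimethyl-3-(triisopropylsilyloxy)cyclohex-3-en-1-yl]propanoate | COC(=O)CC[C@@H]1C(C)(C)C(O[Si](C(C)C)(C(C)C)C(C)C)=CC[C@@]1(C)C=O | intermediate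
7 | 3-methylbut-2-en-1-ol | CC(C)=CCO | starting material
8 | tert-butyldimethyl[(3-methylbut-2-en-1-yl)oxy]silane | CC(C)=CCO[Si](C)(C)C(C)(C)C | intermediate
9 | (2E)-4-(tert-butyldimethylsilyloxy)-2-methylbut-2-en-1-ol | OC/C(C)=C/CO[Si](C)(C)C(C)(C)C | intermediate
10 | [(2E)-4-bromo-3-methylbut-2-en-1-yl]oxy(tert-butyl)dimethylsilane | BrC/C(C)=C/CO[Si](C)(C)C(C)(C)C | intermediate
11 | methyltriphenylphosphonium bromide | C[P+](c1ccccc1)(c1ccccc1)c1ccccc1.[Br-] | starting material
12 | methylenetriphenylphosphorane | C=P(c1ccccc1)(c1ccccc1)c1ccccc1 | intermediate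
13 | [(3E)-5-(tert-butyldimethylsilyloxy)-3-methylpent-3-en-1-yl]triphenylphosphonium bromide | CC(C)(C)[Si](C)(C)OC/C=C(\C)CC[P+](c1ccccc1)(c1ccccc1)c1ccccc1.[Br-] | intermediate
14 | [(3E)-5-(tert-butyldimethylsilyloxy)-3-methylpent-3-en-1-ylidene]triphenylphosphorane | CC(C)(C)[Si](C)(C)OC/C=C(\C)CC=P(c1ccccc1)(c1ccccc1)c1ccccc1 | intermediate
15 | methyl 3-[(1S,6S)-6-[(1Z,4E)-6-(tert-butyldimethylsilyloxy)-4-methylhexa-1,4-dien-1-yl]-2,2,6-trimethyl-3-(triisopropylsilyloxy)cyclohex-3-en-1-yl]propanoate | COC(=O)CC[C@@H]1C(C)(C)C(O[Si](C(C)C)(C(C)C)C(C)C)=CC[C@@]1(C)/C=C\C/C(C)=C/CO[Si](C)(C)C(C)(C)C | intermediate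
16 | Se-phenyl 3-[(1S,6S)-6-[(1Z,4E)-6-(tert-butyldimethylsilyloxy)-4-methylhexa-1,4-dien-1-yl]-2,2,6-trimethyl-3-(triisopropylsilyloxy)cyclohex-3-en-1-yl]propaneselenoate | O=C([Se]c1ccccc1)CC[C@@H]1C(C)(C)C(O[Si](C(C)C)(C(C)C)C(C)C)=CC[C@@]1(C)/C=C\C/C(C)=C/CO[Si](C)(C)C(C)(C)C | intermediate
17 | (1S,4aS,8aR)-1-[(3E)-5-(tert-butyldimethylsilyloxy)-3-methylpent-3-en-1-yl]-5,5,8a-trimethyl-6-(triisopropylsilyloxy)-3,4,4a,5,8,8a-hexahydronaphthalen-2(1H)-one | O=C1CC[C@@H]2C(C)(C)C(O[Si](C(C)C)(C(C)C)C(C)C)=CC[C@@]2(C)[C@@H]1CC/C(C)=C/CO[Si](C)(C)C(C)(C)C | intermediate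
18 | potassium C7=C8 enolate of 17 | [K+].[O-]C1=CC[C@@H]2C(C)(C)C(O[Si](C(C)C)(C(C)C)C(C)C)=CC[C@@]2(C)[C@@H]1CC/C(C)=C/CO[Si](C)(C)C(C)(C)C | intermediate
19 | (1S,4aS,8aR)-1-[(3E)-5-(tert-butyldimethylsilyloxy)-3-methylpent-3-en-1-yl]-5,5,8a-trimethyl-6-(triisopropylsilyloxy)-1,4,4a,5,8,8a-hexahydronaphthalen-2-yl trifluoromethanesulfonate | O=S(=O)(OC1=CC[C@@H]2C(C)(C)C(O[Si](C(C)C)(C(C)C)C(C)C)=CC[C@@]2(C)[C@@H]1CC/C(C)=C/CO[Si](C)(C)C(C)(C)C)C(F)(F)F | intermediate
20 | tert-butyldimethyl{[(2E)-3-methyl-5-[(1R,4aS,8aS)-2,5,5,8a-tetramethyl-6-(triisopropylsilyloxy)-1,4,4a,5,8,8a-hexahydronaphthalen-1-yl]pent-2-en-1-yl]oxy}silane | CC1=CC[C@@H]2C(C)(C)C(O[Si](C(C)C)(C(C)C)C(C)C)=CC[C@@]2(C)[C@@H]1CC/C(C)=C/CO[Si](C)(C)C(C)(C)C | intermediate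
21 | (4aS,5R,8aS)-5-[(3E)-5-hydroxy-3-methylpent-3-en-1-yl]-1,1,4a,6-tetramethyl-3,4,4a,5,8,8a-hexahydronaphthalen-2(1H)-one | CC1=CC[C@@H]2C(C)(C)C(=O)CC[C@@]2(C)[C@@H]1CC/C(C)=C/CO | intermediate
22 | (2R,4aS,5R,8aS)-5-[(3E)-5-hydroxy-3-methylpent-3-en-1-yl]-1,1,4a,6-tetramethyl-1,2,3,4,4a,5,8,8a-octahydronaphthalen-2-ol | CC1=CC[C@@H]2C(C)(C)[C@H](O)CC[C@@]2(C)[C@@H]1CC/C(C)=C/CO | intermediate
23 | 15-bromopentadecanoic acid | OC(=O)CCCCCCCCCCCCCCBr | starting material
24 | 15-bromopentadecan-1-ol | OCCCCCCCCCCCCCCCBr | intermediate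
25 | [(15-bromopentadecyl)oxy](tert-butyl)dimethylsilane | CC(C)(C)[Si](C)(C)OCCCCCCCCCCCCCCCBr | intermediate
26 | [15-(tert-butyldimethylsilyloxy)pentadecyl]magnesium bromide | CC(C)(C)[Si](C)(C)OCCCCCCCCCCCCCCC[Mg]Br | intermediate
27 | chloromagnesium 15-bromopentadecanoate | BrCCCCCCCCCCCCCCC(=O)O[Mg]Cl | intermediate
28 | 30-(tert-butyldimethylsilyloxy)triacontanoic acid | OC(=O)CCCCCCCCCCCCCCCCCCCCCCCCCCCCCO[Si](C)(C)C(C)(C)C | intermediate
29 | (2E)-5-[(1R,4aS,6R,8aS)-6-hydroxy-2,5,5,8a-tetramethyl-1,4,4a,5,6,7,8,8a-octahydronaphthalen-1-yl]-3-methylpent-2-en-1-yl 30-(tert-butyldimethylsilyloxy)triacontanoate | CC1=CC[C@@H]2C(C)(C)[C@H](O)CC[C@@]2(C)[C@@H]1CC/C(C)=C/COC(=O)CCCCCCCCCCCCCCCCCCCCCCCCCCCCCO[Si](C)(C)C(C)(C)C | intermediate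
30 | (2E)-5-[(1R,4aS,6R,8aS)-6-hydroxy-2,5,5,8a-tetramethyl-1,4,4a,5,6,7,8,8a-octahydronaphthalen-1-yl]-3-methylpent-2-en-1-yl 30-hydroxytriacontanoate | CC1=CC[C@@H]2C(C)(C)[C@H](O)CC[C@@]2(C)[C@@H]1CC/C(C)=C/COC(=O)CCCCCCCCCCCCCCCCCCCCCCCCCCCCCO | target

**Step count**

Total step count: 18
Longest linear sequence: 12 steps (7 to 30 through steps 4–13, 17 and 18)

**Steps most likely to fail**

1. Step 3. The tetrasubstituted diene terminus may add too slowly under the chiral catalyst, so that 1,2-addition to the formyl group or desilylation of the diene takes over, and facial discrimination may be incomplete. The fallback sets out from 2 and 5 and comes back at 6, moving enantiocontrol from catalysis to resolution. The cycloaddition is run with a stoichiometric achiral mixed Lewis acid (AlBr3/AlMe3, toluene/CH2Cl2, low temperature), which should give 6 together with its enantiomer, methyl 3-[(1S,6S)-6-formyl-2,2,6-trimethyl-3-(triisopropylsilyloxy)cyclohex-3-en-1-yl]propanoate F1. Condensation of the mixture with (1R,2R)-N,N′-dimethyl-1,2-diphenylethane-1,2-diamine (Et2O, molecular sieves) should give two diastereomeric imidazolidines, the aminal of 6 F2 and the aminal of F1 F3, separable on silica. Mild aqueous acid (pH 4–5) then releases 6 from F2.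

2. Step 10. The acyl radical may be reduced before it cyclises, may attack C11 in the 7-endo mode, or may add too slowly to the hindered, unactivated C9. The fallback sets out from 6 and 10 and comes back at 17; a temporary sulfone at C11 turns C9 into an electron-poor acceptor. Commercial diethyl [(phenylsulfonyl)methyl]phosphonate is alkylated with 10 (NaH, DMF) to the sulfonyl phosphonate F4. Horner–Wadsworth–Emmons reaction of F4 with 6 (NaH, THF) should give the vinyl sulfone ester F5, and i-Bu2AlH (CH2Cl2, −78 °C) the vinyl sulfone aldehyde F6. Radical-chain hydroacylation (dilauroyl peroxide, tert-dodecanethiol cat., benzene, 80 °C) should close ring B by polarity-matched 6-exo addition of the acyl radical to C9 and give the keto sulfone F7. DBU expels benzenesulfinate to the 9(11)-en-8-one F8, and conjugate reduction with [(Ph3P)CuH]6 followed by protonation and base equilibration at C9 gives 17.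

3. Step 9. The Lewis-acidic aluminium reagent may strip the silyl enol ether or ionise the allylic silyl ether. The fallback sets out from 15 and comes back at 16: saponification (LiOH, THF/MeOH/H2O) gives the carboxylic acid F9, which is converted into 16 under neutral conditions with PhSeSePh and PBu3 (CH2Cl2).

Further compounds
F1 | step 3 | methyl 3-[(1S,6S)-6-formyl-2,2,6-trimethyl-3-(triisopropylsilyloxy)cyclohex-3-en-1-yl]propanoate (enantiomer of 6) | COC(=O)CC[C@H]1C(C)(C)C(O[Si](C(C)C)(C(C)C)C(C)C)=CC[C@]1(C)C=O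
F2 | step 3 | (4R,5R)-1,3-dimethyl-4,5-diphenylimidazolidin-2-yl aminal of 6 | COC(=O)CC[C@@H]1C(C)(C)C(O[Si](C(C)C)(C(C)C)C(C)C)=CC[C@@]1(C)C3N(C)[C@H](c2ccccc2)[C@@H](c2ccccc2)N3C
F3 | step 3 | (4R,5R)-1,3-dimethyl-4,5-diphenylimidazolidin-2-yl aminal of F1 | COC(=O)CC[C@H]1C(C)(C)C(O[Si](C(C)C)(C(C)C)C(C)C)=CC[C@]1(C)C3N(C)[C@H](c2ccccc2)[C@@H](c2ccccc2)N3C
F4 | step 10 | diethyl [(3E)-5-(tert-butyldimethylsilyloxy)-3-methyl-1-(phenylsulfonyl)pent-3-en-1-yl]phosphonate (racemic at C1) | CCOP(=O)(OCC)C(C/C(C)=C/CO[Si](C)(C)C(C)(C)C)S(=O)(=O)c1ccccc1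
F5 | step 10 | methyl ester of 15 carrying a phenylsulfonyl group at C11 of the C9=C11 alkene (either alkene geometry) | COC(=O)CC[C@@H]1C(C)(C)C(O[Si](C(C)C)(C(C)C)C(C)C)=CC[C@@]1(C)C=C(C/C(C)=C/CO[Si](C)(C)C(C)(C)C)S(=O)(=O)c1ccccc1
F6 | step 10 | C8 aldehyde from F5 | O=CCC[C@@H]1C(C)(C)C(O[Si](C(C)C)(C(C)C)C(C)C)=CC[C@@]1(C)C=C(C/C(C)=C/CO[Si](C)(C)C(C)(C)C)S(=O)(=O)c1ccccc1
F7 | step 10 | 11-(phenylsulfonyl) derivative of 17 (mixture at C9 and C11) | O=C1CC[C@@H]2C(C)(C)C(O[Si](C(C)C)(C(C)C)C(C)C)=CC[C@@]2(C)C1C(C/C(C)=C/CO[Si](C)(C)C(C)(C)C)S(=O)(=O)c1ccccc1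
F8 | step 10 | 9(11)-dehydro derivative of 17 (exocyclic enone) | O=C1CC[C@@H]2C(C)(C)C(O[Si](C(C)C)(C(C)C)C(C)C)=CC[C@@]2(C)C1=CC/C(C)=C/CO[Si](C)(C)C(C)(C)C
F9 | step 9 | 3-[(1S,6S)-6-[(1Z,4E)-6-(tert-butyldimethylsilyloxy)-4-methylhexa-1,4-dien-1-yl]-2,2,6-trimethyl-3-(triisopropylsilyloxy)cyclohex-3-en-1-yl]propanoic acid | OC(=O)CC[C@@H]1C(C)(C)C(O[Si](C(C)C)(C(C)C)C(C)C)=CC[C@@]1(C)/C=C\C/C(C)=C/CO[Si](C)(C)C(C)(C)C
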